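**Plan**
- Retrosynthesis: the imide bond between N1 and the side-chain carbonyl is cut first. The lactam is then opened at N1–C2 and C5–N1 to an acyclic 3,4-diketo ester, with isopropylamine as the nitrogen source.
- Enabling feature: in the pyrrolidine-2,4-dione ring, C5 (the N-bearing CH) lies next to the C4 ketone, and C4 is screened by the quaternary C3. In the open chain these become one ketone beside CH2 and one beside CMe2, which an enzyme pocket can tell apart.
- The diketo ester is cut at ring bond C3–C4 (aldol of a silyl ketene acetal with a keto aldehyde) and at ring bond C4–C5 (diazomethane carbon joined to an acid chloride). The CH–CCl3 bond goes back to BrCCl3 and crotonic acid.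
- Forward: the chain is built first (radical addition, debromination, resolution, one-carbon extension, aldol, oxidation). The only ring then closes (C5–N1, then N1–C2), and N1 is acylated last.
- Stereochemistry: the two CCl3-bearing centres are the two enantiomers of one resolved acid (R in the C5 arm, S in the N-acyl arm). C5 (R) is set by the enzyme.

Key step: step 9

Assumption: the enantiomer of 1-phenylethylamine whose less soluble salt holds the (R)-acid can be chosen by trial for step 3; the other amine enantiomer then serves in step 4, and the configuration of 5 and 6 is to be secured by X-ray of a salt or by correlation before they are carried on.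

**Step 1**
Reactants: 1 (E)-crotonic acid; 2 bromotrichloromethane
Product: 3 2-bromo-4,4,4-trichloro-3-methylbutanoic acid (racemic; both C2 epimers)
Conditions: 2 (4 equiv, neat), AIBN (5 mol %), 75 °C (or visible-lamp irradiation, 40 °C)
Reagents that add atoms: none
Why: Kharasch atom-transfer radical addition, in which the electrophilic CCl3 radical adds to C3 to give the carboxyl-stabilised C2 radical that takes bromine from BrCCl3 and carries the chain; the C2 epimers converge in step 2.

**Step 2**
Reactants: 3 2-bromo-4,4,4-trichloro-3-methylbutanoic acid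
Product: 4 rac-4,4,4-trichloro-3-methylbutanoic acid
Conditions: Zn dust (1.2 equiv), AcOH, 10–15 °C
Reagents that add atoms: none
Why: Reductive dehalogenation of an α-bromo acid by zinc in acetic acid (zinc enolate, then protonation); with limited zinc and low temperature the activated C–Br bond should be reduced well before the CCl3 group.

**Step 3**
Reactants: 4 rac-4,4,4-trichloro-3-methylbutanoic acid
Product: 5 (3R)-4,4,4-trichloro-3-methylbutanoic acid
Conditions: the appropriate enantiomer of 1-phenylethylamine (1.0 equiv), acetone, crystallise and recrystallise the less soluble salt; then 1 M HCl, Et2O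
Reagents that add atoms: none
Why: Classical resolution through diastereomeric ammonium carboxylate salts; the C3 centre is sorted here, not formed, and the amine is recovered.

**Step 4**
Reactants: 4 4,4,4-trichloro-3-methylbutanoic acid (the S-enriched portion recovered from the mother liquor of step 3)
Product: 6 (3S)-4,4,4-trichloro-3-methylbutanoic acid
Conditions: 1 M HCl, Et2O (recovery); 1-phenylethylamine (1.0 equiv, the enantiomer not used in step 3), acetone, recrystallise; then 1 M HCl, Et2O
Reagents that add atoms: none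
Why: Mirror-image resolution (Marckwald principle): the salt of the antipodal amine with the antipodal acid is the enantiomer of the salt collected in step 3 and should be equally insoluble.

**Step 5**
Reactants: 5 (3R)-4,4,4-trichloro-3-methylbutanoic acid
Product: 8 (4R)-5,5,5-trichloro-1-diazo-4-methylpentan-2-one, via acid chloride 7 (not isolated)
Conditions: (COCl)2 (1.2 equiv), DMF (cat.), CH2Cl2, 0 °C to rt, evaporate; then CH2N2 (3 equiv), Et2O, 0 °C
Reagents that add atoms: diazomethane, C=[N+]=[N-]; oxalyl chloride, O=C(Cl)C(=O)Cl (its chlorine is in 7 only)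
Why: Acid chloride formation followed by acylation of diazomethane (first half of an Arndt–Eistert sequence); excess diazomethane takes up the HCl, and the centre β to the carbonyl cannot epimerise.

**Step 6**
Reactants: 8 (4R)-5,5,5-trichloro-1-diazo-4-methylpentan-2-one
Product: 9 (4R)-5,5,5-trichloro-4-methyl-2-oxopentanal
Conditions: DMDO (1.2 equiv, dry acetone solution), 0 °C; evaporate, strip with toluene, use at once
Reagents that add atoms: dimethyldioxirane, CC1(C)OO1
Why: Dioxirane oxidation of an α-diazoketone to an α-keto aldehyde: oxygen is transferred to the diazo carbon with loss of N2 under neutral conditions, and acetone is the only by-product.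

**Step 7**
Reactants: 9 (4R)-5,5,5-trichloro-4-methyl-2-oxopentanal; 10 1-methoxy-2-methyl-1-(trimethylsilyloxy)prop-1-ene
Product: 12 methyl (6R)-7,7,7-trichloro-3-hydroxy-2,2,6-trimethyl-4-oxoheptanoate (C3 epimers), via trimethylsilyl aldol ether 11 (not isolated)
Conditions: 10 (1.5 equiv), Sc(OTf)3 (5 mol %), CH2Cl2, −78 °C; then 1 M HCl, THF, 0 °C
Reagents that add atoms: none
Why: Mukaiyama aldol addition, in which the Lewis acid activates the aldehyde carbonyl (far more electrophilic than the neighbouring ketone) and the tetrasubstituted ketene acetal forms the C2–C3 bond at its quaternary carbon; the carbinol centre forms without control and is removed in step 8.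

**Step 8**
Reactants: 12 methyl (6R)-7,7,7-trichloro-3-hydroxy-2,2,6-trimethyl-4-oxoheptanoate
Product: 13 methyl (6R)-7,7,7-trichloro-2,2,6-trimethyl-3,4-dioxoheptanoate
Conditions: Dess–Martin periodinane (1.3 equiv), CH2Cl2, 0 °C to rt
Reagents that add atoms: none
Why: Dess–Martin oxidation of an acyloin to the 1,2-diketone; the conditions are neutral and metal-free, so the ester, the CCl3 group and C6 are not at risk.

**Step 9**
Reactants: 13 methyl (6R)-7,7,7-trichloro-2,2,6-trimethyl-3,4-dioxoheptanoate; 14 isopropylamine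
Product: 16 (5R)-3,3-dimethyl-5-[(2R)-3,3,3-trichloro-2-methylpropyl]pyrrolidine-2,4-dione, via amino keto ester 15 (not isolated)
Conditions: engineered (R)-selective amine transaminase (ATA-117 lineage, enlarged small pocket, chosen by screening), pyridoxal 5'-phosphate (1 mM), 14 (1 M), KH2PO4/K2HPO4 buffer (100 mM, pH 8.0), DMSO (15% v/v), 13 at 20 mM, 35 °C, N2 sweep to remove acetone; then 40 °C to complete ring closure
Reagents that add atoms: none
Why: The pyridoxamine form of the cofactor, charged by 14 (which leaves as acetone), condenses with the C4 ketone of 13; the active-site lysine shifts the proton through a quinonoid intermediate, hydrolysis releases amino ketone 15, and its amine attacks the methyl ester with loss of methanol. The closest known reactions are the transaminase monoamination of 1,2-diketones at the less hindered carbonyl and the transaminase-triggered lactamisation of γ-keto esters. The ring closes by 5-exo-trig attack of nitrogen on the ester carbonyl (N1–C2), helped by the gem-dimethyl group; this irreversible closure and the removal of acetone pull the equilibrium forward and take the α-amino ketone away before it can dimerise or epimerise. The new C5 centre (R) is set by the enzyme alone, through lysine protonation of one face of the planar quinonoid, and the remote C6 centre should have little say. The step needs regioselectivity between the two ketones, secured by the quaternary C2 of 13, which blocks imine formation at C3; it also needs a pocket large enough for the CH2CH(CH3)CCl3 arm, hence the engineered variant. The neutral aqueous medium holds no hydride or metal, so the CCl3 group and its neighbouring centre are left alone.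

**Step 10**
Reactants: 6 (3S)-4,4,4-trichloro-3-methylbutanoic acid
Product: 17 (3S)-4,4,4-trichloro-3-methylbutanoyl chloride
Conditions: (COCl)2 (1.2 equiv), DMF (cat.), CH2Cl2, 0 °C to rt; evaporate
Reagents that add atoms: oxalyl chloride, O=C(Cl)C(=O)Cl
Why: Standard acid chloride formation through the Vilsmeier-type chloroiminium species; the β-stereocentre cannot epimerise.

**Step 11**
Reactants: 16 (5R)-3,3-dimethyl-5-[(2R)-3,3,3-trichloro-2-methylpropyl]pyrrolidine-2,4-dione; 17 (3S)-4,4,4-trichloro-3-methylbutanoyl chloride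
Product: 19 (5R)-3,3-dimethyl-1-[(3S)-4,4,4-trichloro-3-methylbutanoyl]-5-[(2R)-3,3,3-trichloro-2-methylpropyl]pyrrolidine-2,4-dione, via lithium amidate 18 (not isolated)
Conditions: LiN(SiMe3)2 (1.0 equiv), THF, −78 °C; then 17 (1.2 equiv), −78 °C; AcOH quench at −78 °C
Reagents that add atoms: none
Why: N-Acylation of a lactam through its lithium amidate: the N–H is the most acidic site and is removed first by exactly one equivalent of base, the amidate attacks the acid chloride at nitrogen, and the cold acidic quench should keep the C5–H next to the ketone from exchanging.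

**Compound list**
1 | (E)-crotonic acid | C/C=C/C(=O)O | starting material
2 | bromotrichloromethane | BrC(Cl)(Cl)Cl | starting material
3 | 2-bromo-4,4,4-trichloro-3-methylbutanoic acid (racemic, C2 epimers) | CC(C(Br)C(=O)O)C(Cl)(Cl)Cl | intermediate
4 | rac-4,4,4-trichloro-3-methylbutanoic acid | CC(CC(=O)O)C(Cl)(Cl)Cl | intermediate
5 | (3R)-4,4,4-trichloro-3-methylbutanoic acid | C[C@H](CC(=O)O)C(Cl)(Cl)Cl | intermediate
6 | (3S)-4,4,4-trichloro-3-methylbutanoic acid | C[C@@H](CC(=O)O)C(Cl)(Cl)Cl | intermediate
7 | (3R)-4,4,4-trichloro-3-methylbutanoyl chloride | C[C@H](CC(=O)Cl)C(Cl)(Cl)Cl | intermediate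
8 | (4R)-5,5,5-trichloro-1-diazo-4-methylpentan-2-one | C[C@H](CC(=O)C=[N+]=[N-])C(Cl)(Cl)Cl | intermediate
9 | (4R)-5,5,5-trichloro-4-methyl-2-oxopentanal | C[C@H](CC(=O)C=O)C(Cl)(Cl)Cl | intermediate
10 | 1-methoxy-2-methyl-1-(trimethylsilyloxy)prop-1-ene | COC(O[Si](C)(C)C)=C(C)C | starting material
11 | methyl (6R)-7,7,7-trichloro-2,2,6-trimethyl-4-oxo-3-[(trimethylsilyl)oxy]heptanoate (C3 epimers) | COC(=O)C(C)(C)C(O[Si](C)(C)C)C(=O)C[C@@H](C)C(Cl)(Cl)Cl | intermediate
12 | methyl (6R)-7,7,7-trichloro-3-hydroxy-2,2,6-trimethyl-4-oxoheptanoate (C3 epimers) | COC(=O)C(C)(C)C(O)C(=O)C[C@@H](C)C(Cl)(Cl)Cl | intermediate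
13 | methyl (6R)-7,7,7-trichloro-2,2,6-trimethyl-3,4-dioxoheptanoate | COC(=O)C(C)(C)C(=O)C(=O)C[C@@H](C)C(Cl)(Cl)Cl | intermediate
14 | isopropylamine | CC(C)N | starting material
15 | methyl (4R,6R)-4-amino-7,7,7-trichloro-2,2,6-trimethyl-3-oxoheptanoate | COC(=O)C(C)(C)C(=O)[C@H](N)C[C@@H](C)C(Cl)(Cl)Cl | intermediate
16 | (5R)-3,3-dimethyl-5-[(2R)-3,3,3-trichloro-2-methylpropyl]pyrrolidine-2,4-dione | C[C@H](C[C@@H]1C(=O)C(C)(C)C(=O)N1)C(Cl)(Cl)Cl | intermediate
17 | (3S)-4,4,4-trichloro-3-methylbutanoyl chloride | C[C@@H](CC(=O)Cl)C(Cl)(Cl)Cl | intermediate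
18 | lithium amidate of 16 | C[C@H](C[C@@H]1C(=O)C(C)(C)C(=O)[N-]1)C(Cl)(Cl)Cl.[Li+] | intermediate
19 | (5R)-3,3-dimethyl-1-[(3S)-4,4,4-trichloro-3-methylbutanoyl]-5-[(2R)-3,3,3-trichloro-2-methylpropyl]pyrrolidine-2,4-dione | C[C@H](C[C@@H]1C(=O)C(C)(C)C(=O)N1C(=O)C[C@H](C)C(Cl)(Cl)Cl)C(Cl)(Cl)Cl | target

**Step count**
Total: 11 steps. Longest linear sequence: 9 steps (1, 2, 3, 5, 6, 7, 8, 9, 11); steps 4 and 10 form the short branch to the acyl chloride.

**Steps most likely to fail**

Step 9. Both flanks of the aminated ketone are large, so no available pocket may accept the substrate. The proton may also be delivered to the wrong face, or the free α-amino ketone may dimerise faster than it closes onto the hindered ester. The fallback sets out from 13 and returns at 16, using an auxiliary in place of the enzyme.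
- Condensation of 13 with (R)-tert-butanesulfinamide (Ti(OEt)4, THF) should occur only at the ketone beside CH2 and give methyl (6R)-4-{[(R)-tert-butylsulfinyl]imino}-7,7,7-trichloro-2,2,6-trimethyl-3-oxoheptanoate F1.
- NaBH4 (THF, −48 °C) should reduce the C=N bond under control of the sulfinyl group, and the C3 ketone as well, to give methyl (4R,6R)-4-{[(R)-tert-butylsulfinyl]amino}-7,7,7-trichloro-3-hydroxy-2,2,6-trimethylheptanoate F2.
- HCl in MeOH removes the sulfinyl group to give methyl (4R,6R)-4-amino-7,7,7-trichloro-3-hydroxy-2,2,6-trimethylheptanoate F3.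
- Et3N in warm MeOH closes F3 to (5R)-4-hydroxy-3,3-dimethyl-5-[(2R)-3,3,3-trichloro-2-methylpropyl]pyrrolidin-2-one F4, and Dess–Martin oxidation of F4 gives 16.
- The sense of induction would have to be checked. Because C6 is fixed, a C5 epimer is a diastereomer and can be separated at F2 or F4. The (S)-auxiliary or LiBH(s-Bu)3 is held in reserve to reverse the sense.

Step 7. The keto aldehyde may hydrate or oligomerise before the aldol takes place, or the nucleophile may add at the ketone. The fallback sets out from 8 and returns at 13, replacing aldol and alcohol oxidation by chain extension and α-oxidation of a ketone.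
- Wolff rearrangement of 8 (PhCO2Ag, Et3N, aqueous dioxane) should pass through the ketene (4R)-5,5,5-trichloro-4-methylpent-1-en-1-one F5 to (4R)-5,5,5-trichloro-4-methylpentanoic acid F6.
- Oxalyl chloride converts F6 to (4R)-5,5,5-trichloro-4-methylpentanoyl chloride F7.
- C-Acylation of ketene acetal 10 by F7 (CH2Cl2, rt) should give methyl (6R)-7,7,7-trichloro-2,2,6-trimethyl-3-oxoheptanoate F8.
- Riley oxidation of F8 (SeO2, aqueous dioxane, 90 °C) at its only enolisable methylene leads to 13.

Step 11. Proton transfer at C5 in the amidate or in the more acidic imide may erode the configuration. O-acylation, or base-induced loss of HCl from the acyl chain, may also compete. The fallback sets out from 16 and returns at 19, taking the C4 ketone out of play during acylation.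
- NaBH4 (MeOH, 0 °C) reduces 16 to the hydroxy lactam F4 already named above.
- TBSOTf and 2,6-lutidine give (5R)-4-[(tert-butyldimethylsilyl)oxy]-3,3-dimethyl-5-[(2R)-3,3,3-trichloro-2-methylpropyl]pyrrolidin-2-one F9.
- LiN(SiMe3)2 (THF, −78 °C) forms the lithium amidate of F9, F10, which 17 acylates to (5R)-4-[(tert-butyldimethylsilyl)oxy]-3,3-dimethyl-1-[(3S)-4,4,4-trichloro-3-methylbutanoyl]-5-[(2R)-3,3,3-trichloro-2-methylpropyl]pyrrolidin-2-one F11.
- HF·pyridine frees (5R)-4-hydroxy-3,3-dimethyl-1-[(3S)-4,4,4-trichloro-3-methylbutanoyl]-5-[(2R)-3,3,3-trichloro-2-methylpropyl]pyrrolidin-2-one F12, and Dess–Martin oxidation of F12 gives 19.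

**Further compounds**
F1 | step 9 | methyl (6R)-4-{[(R)-tert-butylsulfinyl]imino}-7,7,7-trichloro-2,2,6-trimethyl-3-oxoheptanoate | COC(=O)C(C)(C)C(=O)C(=N[S@](=O)C(C)(C)C)C[C@@H](C)C(Cl)(Cl)Cl
F2 | step 9 | methyl (4R,6R)-4-{[(R)-tert-butylsulfinyl]amino}-7,7,7-trichloro-3-hydroxy-2,2,6-trimethylheptanoate (C3 epimers) | COC(=O)C(C)(C)C(O)[C@H](N[S@](=O)C(C)(C)C)C[C@@H](C)C(Cl)(Cl)Cl
F3 | step 9 | methyl (4R,6R)-4-amino-7,7,7-trichloro-3-hydroxy-2,2,6-trimethylheptanoate (C3 epimers) | COC(=O)C(C)(C)C(O)[C@H](N)C[C@@H](C)C(Cl)(Cl)Cl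
F4 | step 9 | (5R)-4-hydroxy-3,3-dimethyl-5-[(2R)-3,3,3-trichloro-2-methylpropyl]pyrrolidin-2-one (C4 epimers) | C[C@H](C[C@@H]1C(O)C(C)(C)C(=O)N1)C(Cl)(Cl)Cl
F5 | step 7 | (4R)-5,5,5-trichloro-4-methylpent-1-en-1-one (ketene) | C[C@H](CC=C=O)C(Cl)(Cl)Cl
F6 | step 7 | (4R)-5,5,5-trichloro-4-methylpentanoic acid | C[C@H](CCC(=O)O)C(Cl)(Cl)Cl
F7 | step 7 | (4R)-5,5,5-trichloro-4-methylpentanoyl chloride | C[C@H](CCC(=O)Cl)C(Cl)(Cl)Cl
F8 | step 7 | methyl (6R)-7,7,7-trichloro-2,2,6-trimethyl-3-oxoheptanoate | COC(=O)C(C)(C)C(=O)CC[C@@H](C)C(Cl)(Cl)Cl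
F9 | step 11 | (5R)-4-[(tert-butyldimethylsilyl)oxy]-3,3-dimethyl-5-[(2R)-3,3,3-trichloro-2-methylpropyl]pyrrolidin-2-one (C4 epimers) | C[C@H](C[C@@H]1C(O[Si](C)(C)C(C)(C)C)C(C)(C)C(=O)N1)C(Cl)(Cl)Cl
F10 | step 11 | lithium amidate of F9 | C[C@H](C[C@@H]1C(O[Si](C)(C)C(C)(C)C)C(C)(C)C(=O)[N-]1)C(Cl)(Cl)Cl.[Li+]
F11 | step 11 | (5R)-4-[(tert-butyldimethylsilyl)oxy]-3,3-dimethyl-1-[(3S)-4,4,4-trichloro-3-methylbutanoyl]-5-[(2R)-3,3,3-trichloro-2-methylpropyl]pyrrolidin-2-one (C4 epimers) | C[C@H](C[C@@H]1C(O[Si](C)(C)C(C)(C)C)C(C)(C)C(=O)N1C(=O)C[C@H](C)C(Cl)(Cl)Cl)C(Cl)(Cl)Cl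
F12 | step 11 | (5R)-4-hydroxy-3,3-dimethyl-1-[(3S)-4,4,4-trichloro-3-methylbutanoyl]-5-[(2R)-3,3,3-trichloro-2-methylpropyl]pyrrolidin-2-one (C4 epimers) | C[C@H](C[C@@H]1C(O)C(C)(C)C(=O)N1C(=O)C[C@H](C)C(Cl)(Cl)Cl)C(Cl)(Cl)Cl
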